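**Plan**

- Retrosynthesis: the butenolide is cut from the side chain at its ring C–CH2 bond. The cyclopentane is cut at the angular C(OH)–CMe2 bond and at the CH2–CH(ring fusion) bond. The cycloheptane is cut at CH(CH3)–CH2 and at the bond that joins the later carbinol carbon to the later ring-fusion carbon.
- Enabling feature: in the seven-membered ring the ketone carbon and the angular carbinol carbon flank the ring-fusion CH, and the CH(CH3) sits beside the quaternary carbon. With the ketone as a silyl enol ether this ring is a cyclohepta-1,4-diene, the Cope product of a cis-dialkenylcyclopropane built on C(carbinol)–CH2–C(ketone).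
- Forward: an acyclic 2-siloxy-1,3-diene and a vinyldiazoacetate give the seven-membered ring in one operation. The enol ether is methylated to the quaternary centre, the CH2 between the two oxygenated carbons is alkylated with an epoxy iodide, and the helper ester carbon is excised to the second ketone. A trivalent-titanium epoxide radical closure then forms the cyclopentane, and the butenolide is coupled last.
- Stereochemistry: CH(CH3) from the chiral dirhodium catalyst (step 7); the quaternary carbon by methylation anti to that methyl (step 8); the secondary carbinol from Sharpless epoxidation (step 9); the angular carbinol by relay from the epoxide carbon in the radical closure (step 13); the ring-fusion CH by equilibration next to the ketone (step 14).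

Key step: step 7

Assumption: the facial sense of Rh2(S-DOSP)4 on this 1,1-disubstituted silyl enol ether is taken from the behaviour of this catalyst family with styrene-type alkenes; if the first adduct proves antipodal, Rh2(R-DOSP)4 is used instead.

**Route**

Step 1
Reactants: 1 3-(triphenyl-λ5-phosphanylidene)oxolan-2-one; 2 acetaldehyde
Product: 3 (3E)-3-ethylideneoxolan-2-one
Conditions: CH2Cl2, 23 °C, excess 2, sealed vessel
Reagents that add atoms: none
Why: Wittig olefination with a stabilized lactone ylide should give the E-alkylidene lactone (methyl anti to the carbonyl), the geometry the diene needs later.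

Step 2
Reactants: 3 (3E)-3-ethylideneoxolan-2-one
Product: 4 (2E)-2-(2-hydroxyethyl)-N-methoxy-N-methylbut-2-enamide
Conditions: MeNH(OMe)·HCl, Me3Al, CH2Cl2, 0 → 23 °C
Reagents that add atoms: N,O-dimethylhydroxylamine hydrochloride CNOC.Cl
Why: Aluminium-amide aminolysis of the lactone (Weinreb amide formation) should open the ring without touching the trisubstituted alkene; the product is silylated without delay to prevent relactonization.

Step 3
Reactants: 4 (2E)-2-(2-hydroxyethyl)-N-methoxy-N-methylbut-2-enamide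
Product: 5 (2E)-2-{2-[(tert-butyldiphenylsilyl)oxy]ethyl}-N-methoxy-N-methylbut-2-enamide
Conditions: TBDPSCl, imidazole, CH2Cl2, 23 °C
Reagents that add atoms: tert-butyl(chloro)diphenylsilane CC(C)(C)[Si](Cl)(c1ccccc1)c1ccccc1
Why: Standard silylation of the primary alcohol gives an ether that should survive base, fluoride at low temperature, carbenoid and radical steps.

Step 4
Reactants: 5 (2E)-2-{2-[(tert-butyldiphenylsilyl)oxy]ethyl}-N-methoxy-N-methylbut-2-enamide
Product: 6 (3E)-3-{2-[(tert-butyldiphenylsilyl)oxy]ethyl}pent-3-en-2-one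
Conditions: MeMgBr, THF, 0 °C; cold NH4Cl quench
Reagents that add atoms: methylmagnesium bromide C[Mg]Br
Why: Grignard addition to the Weinreb amide should stop at the methyl ketone through the chelated tetrahedral intermediate, with the alkene geometry unchanged.

Step 5
Reactants: 6 (3E)-3-{2-[(tert-butyldiphenylsilyl)oxy]ethyl}pent-3-en-2-one
Product: 7 (3E)-2-[(tert-butyldimethylsilyl)oxy]-3-{2-[(tert-butyldiphenylsilyl)oxy]ethyl}penta-1,3-diene
Conditions: TBSOTf, Et3N, CH2Cl2, 0 °C
Reagents that add atoms: tert-butyldimethylsilyl trifluoromethanesulfonate CC(C)(C)[Si](C)(C)OS(=O)(=O)C(F)(F)F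
Why: Soft enolization and O-silylation at the methyl group should give the cross-conjugated 2-siloxy-1,3-diene.

Step 6
Reactants: 8 methyl but-3-enoate
Product: 9 methyl 2-diazobut-3-enoate
Conditions: 4-acetamidobenzenesulfonyl azide, DBU, MeCN, 0 °C; used cold and at once
Reagents that add atoms: 4-acetamidobenzenesulfonyl azide CC(=O)Nc1ccc(cc1)S(=O)(=O)N=[N+]=[N-]
Why: Regitz diazo transfer to the methylene activated by both the ester and the vinyl group should give the vinyldiazoacetate, which is kept cold because it cyclizes to a pyrazole on standing.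

Step 7
Reactants: 7 (3E)-2-[(tert-butyldimethylsilyl)oxy]-3-{2-[(tert-butyldiphenylsilyl)oxy]ethyl}penta-1,3-diene; 9 methyl 2-diazobut-3-enoate
Product: 11 methyl (4R)-6-[(tert-butyldimethylsilyl)oxy]-5-{2-[(tert-butyldiphenylsilyl)oxy]ethyl}-4-methylcyclohepta-1,5-diene-1-carboxylate, via cis-dialkenylcyclopropane 10 (not isolated)
Conditions: Rh2(S-DOSP)4 [tetrakis((S)-1-(4-dodecylphenylsulfonyl)prolinato)dirhodium] (1 mol %), hexanes, slow addition of 9 at −78 °C, → 23 °C, then 60 °C
Reagents that add atoms: none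
Why: Loss of N2 gives a rhodium vinylcarbenoid that should cyclopropanate only the electron-rich CH2=C(OSi) double bond of 7, and the cis-1,2-dialkenylcyclopropane 10 then undergoes a Cope rearrangement that breaks the ring bond between the carbenoid carbon and the siloxy carbon. The closest known reaction type is the tandem cyclopropanation/Cope rearrangement (formal (4+3) cycloaddition) of vinyldiazoacetates with 2-siloxy-1,3-dienes under chiral dirhodium prolinate catalysis. The three-membered ring closes by concerted (2+1) carbenoid addition and the seven-membered ring by a concerted [3,3] sigmatropic ring expansion through a boat transition state. The one stereocentre that survives, the ring CH(CH3), is set by transfer of the catalyst-controlled cyclopropane configuration through the boat, in which the methyl of the E-alkenyl arm must point outward. The step needs site selectivity, which the contrast between the unhindered enol-ether double bond and the trisubstituted one secures, and cis placement of the two alkenyl arms, which the end-on approach favours (any trans isomer should rearrange on warming). It also needs suppression of attack at the vinyl terminus of the carbenoid, for which hydrocarbon solvent and low temperature are chosen.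

Step 8
Reactants: 11 methyl (4R)-6-[(tert-butyldimethylsilyl)oxy]-5-{2-[(tert-butyldiphenylsilyl)oxy]ethyl}-4-methylcyclohepta-1,5-diene-1-carboxylate
Product: 12 methyl (4R,5R)-5-{2-[(tert-butyldiphenylsilyl)oxy]ethyl}-4,5-dimethyl-6-oxocyclohept-1-ene-1-carboxylate
Conditions: tris(dimethylamino)sulfonium difluorotrimethylsilicate (TASF), MeI (excess), THF, −78 → 0 °C
Reagents that add atoms: iodomethane CI
Why: Fluoride should cleave only the silyl enol ether to a regiodefined enolate that is methylated faster than it equilibrates (regiospecific alkylation of a silyl enol ether), with MeI approaching anti to the neighbouring ring methyl so that the quaternary carbon forms with the two methyls trans.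

Step 9
Reactants: 13 3-methylbut-2-en-1-ol
Product: 14 [(2S)-3,3-dimethyloxiran-2-yl]methanol
Conditions: Ti(OiPr)4 (10 mol %), L-(+)-diethyl tartrate (12 mol %), tBuOOH, 4 Å MS, CH2Cl2, −20 °C
Reagents that add atoms: tert-butyl hydroperoxide CC(C)(C)OO
Why: Sharpless asymmetric epoxidation with the L-(+)-tartrate should deliver oxygen to the face that gives the (S)-epoxy alcohol, the source of the secondary carbinol centre.

Step 10
Reactants: 14 [(2S)-3,3-dimethyloxiran-2-yl]methanol
Product: 15 (3R)-3-(iodomethyl)-2,2-dimethyloxirane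
Conditions: I2, PPh3, imidazole, Et2O/MeCN, 0 °C
Reagents that add atoms: iodine II
Why: Appel-type iodination of the primary alcohol under imidazole buffering should leave the epoxide intact (the descriptor changes only because iodine raises the CIP rank of the CH2 group).

Step 11
Reactants: 12 methyl (4R,5R)-5-{2-[(tert-butyldiphenylsilyl)oxy]ethyl}-4,5-dimethyl-6-oxocyclohept-1-ene-1-carboxylate; 15 (3R)-3-(iodomethyl)-2,2-dimethyloxirane
Product: 16 methyl (4R,5R)-5-{2-[(tert-butyldiphenylsilyl)oxy]ethyl}-7-{[(2S)-3,3-dimethyloxiran-2-yl]methyl}-4,5-dimethyl-6-oxocyclohept-1-ene-1-carboxylate (both C7 epimers)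
Conditions: LiHMDS (1.0 equiv), THF, −78 °C; then 15, DMPU, −78 → −30 °C
Reagents that add atoms: none
Why: The ketone has only one enolizable carbon (the other is quaternary), and SN2 alkylation of its lithium dienolate at the α-carbon by the primary iodide should attach the epoxy arm; the new CH centre need not be controlled because it becomes labile again after step 12.

Step 12
Reactants: 16 methyl (4R,5R)-5-{2-[(tert-butyldiphenylsilyl)oxy]ethyl}-7-{[(2S)-3,3-dimethyloxiran-2-yl]methyl}-4,5-dimethyl-6-oxocyclohept-1-ene-1-carboxylate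
Product: 18 (4R,5R)-4-{2-[(tert-butyldiphenylsilyl)oxy]ethyl}-2-{[(2S)-3,3-dimethyloxiran-2-yl]methyl}-4,5-dimethylcycloheptane-1,3-dione (C2 epimers), via silyl ketene acetal 17 (not isolated)
Conditions: Cu(OAc)2 (5 mol %), 1,2-bis(diphenylphosphino)benzene (5 mol %), PhMe2SiH, PhMe, 23 °C; solvent exchange to CH2Cl2; O3, −78 °C; Me2S
Reagents that add atoms: ozone [O-][O+]=O
Why: Copper-hydride 1,4-hydrosilylation of the enoate (faster than reduction of the hindered ketone) should give the silyl ketene acetal, whose electron-rich C=C is cleaved by ozone to the ring ketone; this excises the helper ester carbon as a carbonate under neutral conditions that spare the epoxide (oxidative degradation of an ester through its ketene acetal).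

Step 13
Reactants: 18 (4R,5R)-4-{2-[(tert-butyldiphenylsilyl)oxy]ethyl}-2-{[(2S)-3,3-dimethyloxiran-2-yl]methyl}-4,5-dimethylcycloheptane-1,3-dione
Product: 19 (2S,3aR,5R,6R,8aS)-5-{2-[(tert-butyldiphenylsilyl)oxy]ethyl}-2,8a-dihydroxy-1,1,5,6-tetramethyloctahydroazulen-4(1H)-one (cis-fused)
Conditions: Cp2TiCl2 (2.5 equiv), Mn dust, THF, 23 °C (gives Cp2TiCl, trivalent titanium); slow addition of 18; aq. NaH2PO4
Reagents that add atoms: none
Why: Cp2TiCl should open the epoxide homolytically at its tertiary carbon, and the radical should add 5-exo to the less hindered ring carbonyl (the other is flanked by the quaternary carbon), the alkoxy radical being reduced by a second trivalent titanium (titanocene-mediated epoxy-ketone radical cyclization). In the chair-like transition state the titanium-oxy group and the ring branch sit pseudo-equatorial, so the new tertiary OH should come out trans to the secondary OH and the ring fusion cis.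

Step 14
Reactants: 19 (2S,3aR,5R,6R,8aS)-5-{2-[(tert-butyldiphenylsilyl)oxy]ethyl}-2,8a-dihydroxy-1,1,5,6-tetramethyloctahydroazulen-4(1H)-one
Product: 20 (2S,3aS,5R,6R,8aS)-5-{2-[(tert-butyldiphenylsilyl)oxy]ethyl}-2,8a-dihydroxy-1,1,5,6-tetramethyloctahydroazulen-4(1H)-one (trans-fused)
Conditions: DBU (0.5 equiv), PhMe, 23 → 40 °C
Reagents that add atoms: none
Why: The ring-fusion CH is α to the ketone, and reversible enolization should settle it in the trans-fused arrangement, expected to be the more stable one for a hydroazulenone with the ketone in the seven-membered ring next to the fusion; DBU is too weak to form the alkoxide needed for retro-aldol opening.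

Step 15
Reactants: 20 (2S,3aS,5R,6R,8aS)-5-{2-[(tert-butyldiphenylsilyl)oxy]ethyl}-2,8a-dihydroxy-1,1,5,6-tetramethyloctahydroazulen-4(1H)-one
Product: 21 (2S,3aS,5R,6R,8aS)-2,8a-dihydroxy-5-(2-hydroxyethyl)-1,1,5,6-tetramethyloctahydroazulen-4(1H)-one
Conditions: HF·pyridine, pyridine, THF, 0 → 23 °C
Reagents that add atoms: none
Why: Buffered fluoride desilylation should free the primary alcohol without the basic conditions that would endanger the β-hydroxy ketone.

Step 16
Reactants: 21 (2S,3aS,5R,6R,8aS)-2,8a-dihydroxy-5-(2-hydroxyethyl)-1,1,5,6-tetramethyloctahydroazulen-4(1H)-one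
Product: 22 (2S,3aS,5R,6R,8aS)-2,8a-dihydroxy-5-(2-iodoethyl)-1,1,5,6-tetramethyloctahydroazulen-4(1H)-one
Conditions: I2, PPh3, imidazole, CH2Cl2, 0 °C
Reagents that add atoms: iodine II
Why: Appel iodination should select the primary alcohol over the neopentyl secondary and the tertiary alcohol.

Step 17
Reactants: 22 (2S,3aS,5R,6R,8aS)-2,8a-dihydroxy-5-(2-iodoethyl)-1,1,5,6-tetramethyloctahydroazulen-4(1H)-one; 23 4-bromofuran-2(5H)-one
Product: 25 (2S,3aS,5R,6R,8aS)-2,8a-dihydroxy-1,1,5,6-tetramethyl-5-[2-(5-oxo-2,5-dihydrofuran-3-yl)ethyl]octahydroazulen-4(1H)-one, via alkylzinc iodide 24 (not isolated)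
Conditions: Zn dust (activated with TMSCl and BrCH2CH2Br), DMA, 40 °C; then 23, Pd2(dba)3 (2.5 mol %), P(o-tol)3 (10 mol %), 23 → 40 °C
Reagents that add atoms: none
Why: Zinc insertion into the primary iodide should give an alkylzinc iodide that tolerates the ketone and the hindered hydroxyl groups, and Negishi coupling with the vinylogous acyl bromide should attach the butenolide at its β-carbon under near-neutral conditions.

**Compound list**

1 | 3-(triphenyl-λ5-phosphanylidene)oxolan-2-one | O=C1OCCC1=P(c1ccccc1)(c1ccccc1)c1ccccc1 | starting material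
2 | acetaldehyde | CC=O | starting material
3 | (3E)-3-ethylideneoxolan-2-one | C/C=C1/C(=O)OCC1 | intermediate
4 | (2E)-2-(2-hydroxyethyl)-N-methoxy-N-methylbut-2-enamide | C/C=C(\CCO)C(=O)N(C)OC | intermediate
5 | (2E)-2-{2-[(tert-butyldiphenylsilyl)oxy]ethyl}-N-methoxy-N-methylbut-2-enamide | C/C=C(\CCO[Si](c1ccccc1)(c1ccccc1)C(C)(C)C)C(=O)N(C)OC | intermediate
6 | (3E)-3-{2-[(tert-butyldiphenylsilyl)oxy]ethyl}pent-3-en-2-one | C/C=C(\CCO[Si](c1ccccc1)(c1ccccc1)C(C)(C)C)C(C)=O | intermediate
7 | (3E)-2-[(tert-butyldimethylsilyl)oxy]-3-{2-[(tert-butyldiphenylsilyl)oxy]ethyl}penta-1,3-diene | C/C=C(\CCO[Si](c1ccccc1)(c1ccccc1)C(C)(C)C)C(=C)O[Si](C)(C)C(C)(C)C | intermediate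
8 | methyl but-3-enoate | C=CCC(=O)OC | starting material
9 | methyl 2-diazobut-3-enoate | C=CC(=[N+]=[N-])C(=O)OC | intermediate
10 | methyl (1S,2R)-2-[(tert-butyldimethylsilyl)oxy]-2-{(2E)-5-[(tert-butyldiphenylsilyl)oxy]pent-2-en-3-yl}-1-ethenylcyclopropane-1-carboxylate | C=C[C@@]1(C(=O)OC)C[C@@]1(O[Si](C)(C)C(C)(C)C)/C(CCO[Si](c1ccccc1)(c1ccccc1)C(C)(C)C)=C/C | intermediate
11 | methyl (4R)-6-[(tert-butyldimethylsilyl)oxy]-5-{2-[(tert-butyldiphenylsilyl)oxy]ethyl}-4-methylcyclohepta-1,5-diene-1-carboxylate | C[C@@H]1CC=C(C(=O)OC)CC(O[Si](C)(C)C(C)(C)C)=C1CCO[Si](c1ccccc1)(c1ccccc1)C(C)(C)C | intermediate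
12 | methyl (4R,5R)-5-{2-[(tert-butyldiphenylsilyl)oxy]ethyl}-4,5-dimethyl-6-oxocyclohept-1-ene-1-carboxylate | C[C@@H]1CC=C(C(=O)OC)CC(=O)[C@]1(C)CCO[Si](c1ccccc1)(c1ccccc1)C(C)(C)C | intermediate
13 | 3-methylbut-2-en-1-ol | CC(C)=CCO | starting material
14 | [(2S)-3,3-dimethyloxiran-2-yl]methanol | OC[C@@H]1OC1(C)C | intermediate
15 | (3R)-3-(iodomethyl)-2,2-dimethyloxirane | IC[C@@H]1OC1(C)C | intermediate
16 | methyl (4R,5R)-5-{2-[(tert-butyldiphenylsilyl)oxy]ethyl}-7-{[(2S)-3,3-dimethyloxiran-2-yl]methyl}-4,5-dimethyl-6-oxocyclohept-1-ene-1-carboxylate (C7 epimers) | C[C@@H]1CC=C(C(=O)OC)C(C[C@@H]2OC2(C)C)C(=O)[C@]1(C)CCO[Si](c1ccccc1)(c1ccccc1)C(C)(C)C | intermediate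
17 | dimethyl(phenyl)silyl methyl ketene acetal of the saturated ester from 16 (exocyclic C=C(OMe)OSiMe2Ph on the ring) | C[C@@H]1CCC(=C(OC)O[Si](C)(C)c2ccccc2)C(C[C@@H]2OC2(C)C)C(=O)[C@]1(C)CCO[Si](c1ccccc1)(c1ccccc1)C(C)(C)C | intermediate
18 | (4R,5R)-4-{2-[(tert-butyldiphenylsilyl)oxy]ethyl}-2-{[(2S)-3,3-dimethyloxiran-2-yl]methyl}-4,5-dimethylcycloheptane-1,3-dione (C2 epimers) | C[C@@H]1CCC(=O)C(C[C@@H]2OC2(C)C)C(=O)[C@]1(C)CCO[Si](c1ccccc1)(c1ccccc1)C(C)(C)C | intermediate
19 | (2S,3aR,5R,6R,8aS)-5-{2-[(tert-butyldiphenylsilyl)oxy]ethyl}-2,8a-dihydroxy-1,1,5,6-tetramethyloctahydroazulen-4(1H)-one (cis-fused) | C[C@@H]1CC[C@]2(O)[C@@H](C[C@H](O)C2(C)C)C(=O)[C@]1(C)CCO[Si](c1ccccc1)(c1ccccc1)C(C)(C)C | intermediate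
20 | (2S,3aS,5R,6R,8aS)-5-{2-[(tert-butyldiphenylsilyl)oxy]ethyl}-2,8a-dihydroxy-1,1,5,6-tetramethyloctahydroazulen-4(1H)-one (trans-fused) | C[C@@H]1CC[C@]2(O)[C@H](C[C@H](O)C2(C)C)C(=O)[C@]1(C)CCO[Si](c1ccccc1)(c1ccccc1)C(C)(C)C | intermediate
21 | (2S,3aS,5R,6R,8aS)-2,8a-dihydroxy-5-(2-hydroxyethyl)-1,1,5,6-tetramethyloctahydroazulen-4(1H)-one | C[C@@H]1CC[C@]2(O)[C@H](C[C@H](O)C2(C)C)C(=O)[C@]1(C)CCO | intermediate
22 | (2S,3aS,5R,6R,8aS)-2,8a-dihydroxy-5-(2-iodoethyl)-1,1,5,6-tetramethyloctahydroazulen-4(1H)-one | C[C@@H]1CC[C@]2(O)[C@H](C[C@H](O)C2(C)C)C(=O)[C@]1(C)CCI | intermediate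
23 | 4-bromofuran-2(5H)-one | O=C1C=C(Br)CO1 | starting material
24 | alkylzinc iodide from 22 | C[C@@H]1CC[C@]2(O)[C@H](C[C@H](O)C2(C)C)C(=O)[C@]1(C)CC[Zn]I | intermediate
25 | (2S,3aS,5R,6R,8aS)-2,8a-dihydroxy-1,1,5,6-tetramethyl-5-[2-(5-oxo-2,5-dihydrofuran-3-yl)ethyl]octahydroazulen-4(1H)-one | C[C@@H]1CC[C@]2(O)[C@H](C[C@H](O)C2(C)C)C(=O)[C@]1(C)CCC1=CC(=O)OC1 | target

**Step count**

Total step count: 17. Longest linear sequence: 14 steps (steps 1 to 5, 7, 8 and 11 to 17).

**Steps most likely to fail**

Step 7. The very electron-rich enol ether may attack the carbenoid at its vinyl terminus and lead to five-membered products. The cyclopropane may also form with its two alkenyl arms trans, and the catalyst's facial control over a 1,1-disubstituted enol ether may be modest. The fallback moves the stereocontrol from the catalyst to a covalently bound auxiliary and sets out from 7. But-3-enoic acid is esterified with (S)-pantolactone (DCC, DMAP, CH2Cl2) to (3S)-4,4-dimethyl-2-oxooxolan-3-yl but-3-enoate F1. Diazo transfer as in step 6 gives (3S)-4,4-dimethyl-2-oxooxolan-3-yl 2-diazobut-3-enoate F2. With 7 and the achiral catalyst Rh2(O2CC7H15)4 in refluxing pentane, F2 should give the pantolactonyl dialkenylcyclopropane ester F3 (not isolated) and from it the pantolactonyl cycloheptadiene ester F4, the auxiliary shielding one face of the carbenoid. Methylation as in step 8 gives the pantolactonyl keto ester F5, and methanolysis (K2CO3, MeOH, 0 °C) returns the route at 12 with recovery of the auxiliary. If the auxiliary induces the opposite sense, its antipode is used.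

Step 13. The tertiary radical may be reduced by a second trivalent titanium or lose a β-hydrogen before it reaches the hindered carbonyl. The transfer of configuration from the epoxide-derived carbinol carbon to the new angular carbinol carbon may also be weak, or may run the other way and give the cis-1,3-diol. The fallback sets the secondary carbinol after the ring closure and sets out from 12 and 13. Epoxidation of 13 with D-(−)-diethyl tartrate gives [(2R)-3,3-dimethyloxiran-2-yl]methanol F6, and iodination as in step 10 gives (3S)-3-(iodomethyl)-2,2-dimethyloxirane F7. Alkylation of 12 with F7 as in step 11 gives the epimeric epoxy ester F8. The conditions of step 12 take it through the epimeric silyl ketene acetal F9 (not isolated) to the epimeric epoxy dione F10. Closure with Cp2TiCl in the cis sense then gives the cis-diol F11, which has the target configuration at the angular carbinol. Its secondary alcohol is oxidized with the periodinane 1,1,1-triacetoxy-1,1-dihydro-1,2-benziodoxol-3(1H)-one to the β-hydroxy ketone F12. Hydroxyl-directed reduction with Me4NBH(OAc)3 (AcOH/MeCN, −20 °C) delivers hydride cis to the angular OH and returns the route at 19.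

Step 14. The equilibrium at the ring-fusion carbon may not favour the trans-fused ketone, and the β-hydroxy ketone may open by retro-aldol cleavage or lose water under base. The fallback replaces thermodynamic control by kinetic protonation and sets out from 19. Silylation of both hydroxyl groups (TMSOTf, 2,6-lutidine, CH2Cl2, −78 °C) gives the cis-fused bis(trimethylsilyl) ether F13. Deprotonation at the only α-CH (LDA, THF, −78 °C) and quenching at −78 °C with 2,6-di-tert-butyl-4-methylphenol should protonate the enolate anti to the neighbouring angular silyloxy group and give the trans-fused bis(trimethylsilyl) ether F14. The conditions of step 15 remove all three silyl groups and return the route at 21.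

Further compounds
F1 | step 7 | (3S)-4,4-dimethyl-2-oxooxolan-3-yl but-3-enoate | C=CCC(=O)O[C@@H]1C(=O)OCC1(C)C
F2 | step 7 | (3S)-4,4-dimethyl-2-oxooxolan-3-yl 2-diazobut-3-enoate | C=CC(=[N+]=[N-])C(=O)O[C@@H]1C(=O)OCC1(C)C
F3 | step 7 | pantolactonyl ester analogue of cyclopropane 10 | C=C[C@@]1(C(=O)O[C@@H]2C(=O)OCC2(C)C)C[C@@]1(O[Si](C)(C)C(C)(C)C)/C(CCO[Si](c1ccccc1)(c1ccccc1)C(C)(C)C)=C/C
F4 | step 7 | pantolactonyl ester analogue of cycloheptadiene 11 | C[C@@H]1CC=C(C(=O)O[C@@H]2C(=O)OCC2(C)C)CC(O[Si](C)(C)C(C)(C)C)=C1CCO[Si](c1ccccc1)(c1ccccc1)C(C)(C)C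
F5 | step 7 | pantolactonyl ester analogue of keto ester 12 | C[C@@H]1CC=C(C(=O)O[C@@H]2C(=O)OCC2(C)C)CC(=O)[C@]1(C)CCO[Si](c1ccccc1)(c1ccccc1)C(C)(C)C
F6 | step 13 | [(2R)-3,3-dimethyloxiran-2-yl]methanol | OC[C@H]1OC1(C)C
F7 | step 13 | (3S)-3-(iodomethyl)-2,2-dimethyloxirane | IC[C@H]1OC1(C)C
F8 | step 13 | epoxide epimer of 16 with a (2R)-oxirane | C[C@@H]1CC=C(C(=O)OC)C(C[C@H]2OC2(C)C)C(=O)[C@]1(C)CCO[Si](c1ccccc1)(c1ccccc1)C(C)(C)C
F9 | step 13 | epoxide epimer of silyl ketene acetal 17 | C[C@@H]1CCC(=C(OC)O[Si](C)(C)c2ccccc2)C(C[C@H]2OC2(C)C)C(=O)[C@]1(C)CCO[Si](c1ccccc1)(c1ccccc1)C(C)(C)C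
F10 | step 13 | epoxide epimer of dione 18 | C[C@@H]1CCC(=O)C(C[C@H]2OC2(C)C)C(=O)[C@]1(C)CCO[Si](c1ccccc1)(c1ccccc1)C(C)(C)C
F11 | step 13 | (2R,3aR,5R,6R,8aS)-5-{2-[(tert-butyldiphenylsilyl)oxy]ethyl}-2,8a-dihydroxy-1,1,5,6-tetramethyloctahydroazulen-4(1H)-one (cis-diol) | C[C@@H]1CC[C@]2(O)[C@@H](C[C@@H](O)C2(C)C)C(=O)[C@]1(C)CCO[Si](c1ccccc1)(c1ccccc1)C(C)(C)C
F12 | step 13 | (3aR,5R,6R,8aS)-5-{2-[(tert-butyldiphenylsilyl)oxy]ethyl}-8a-hydroxy-1,1,5,6-tetramethylhexahydroazulene-2,4(1H,3H)-dione | C[C@@H]1CC[C@]2(O)[C@@H](CC(=O)C2(C)C)C(=O)[C@]1(C)CCO[Si](c1ccccc1)(c1ccccc1)C(C)(C)C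
F13 | step 14 | bis(trimethylsilyl) ether of 19 (cis-fused) | C[C@@H]1CC[C@]2(O[Si](C)(C)C)[C@@H](C[C@H](O[Si](C)(C)C)C2(C)C)C(=O)[C@]1(C)CCO[Si](c1ccccc1)(c1ccccc1)C(C)(C)C
F14 | step 14 | bis(trimethylsilyl) ether of 20 (trans-fused) | C[C@@H]1CC[C@]2(O[Si](C)(C)C)[C@H](C[C@H](O[Si](C)(C)C)C2(C)C)C(=O)[C@]1(C)CCO[Si](c1ccccc1)(c1ccccc1)C(C)(C)C
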